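Compound numbers refer to the steps and the compound list further down.

## Analysis of the target

The target is a flavonol: a benzo-fused 4H-pyran-4-one (rings A and C) with an aryl ring B on C2 and oxygen on C3, C5, C7, C3' and C4'. It has no stereocentre and no side chain, so the only stereochemical events in a synthesis are transient ones in ring C. The enolic hydroxyl on C3 and the phenol on C3' are hydrogen sulfate esters, while the hydroxyls on C5, C7 and C4' are free. Sulfate monoesters are strongly acidic, very polar and hydrolyse under acid, so they must be introduced late, and the three free phenols must then be unmasked under neutral conditions. The difficulty is therefore less the skeleton than sorting five hydroxyls into two sets. Direct sulfation of the pentahydroxyflavone would go first to the acidic 7- and 4'-hydroxyls, the opposite of what is wanted, and the 3-hydroxyl is chelated to the C4 carbonyl and sluggish. The strategy rests on ring A: O1 on C8a and the acyl carbon C4 on C4a are ortho to each other, and the C5 oxygen sits on the other side of C4a. This contiguous pattern is what a 3-alkoxybenzyne delivers when an oxygen nucleophile adds to its distal carbon and an acyl group is taken up at the proximal one. If the acyl partner is an α-alkoxycinnamic acid, it brings C2, C3, C4, ring B and the C3 oxygen with it.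

## Retrosynthetic reasoning

**24 to 23.** The three O–CH2Ph bonds on O5, O7 and O4' are cut. Hydrogenolysis is the one deprotection that is neutral and leaves sulfate esters alone, so benzyl is the mask for every phenol that stays free. The forward step must cleave three ethers without hydrolysing the sulfates or saturating C2=C3.

**23 to 22.** Both S–O bonds are cut. Compound 22 has free hydroxyls only on C3 and C3', so the forward step needs no selectivity between hydroxyls, only complete sulfation with a sulfating agent.

**22 to 21.** The two hydroxyls are traced back to methoxymethyl acetals. These survive base, fluoride, organolithium reagents and a quinone oxidant, and fall to dilute acid that leaves benzyl ethers intact. One kind of protecting group on the oxygens to be sulfated and another on the oxygens to be freed writes the substitution pattern of 24 into the building blocks.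

**21 to 20.** Two hydrogens are added across C2=C3. The flavone is taken back to flavanone 20 because ring closure by conjugate addition gives the saturated ring C. The forward dehydrogenation erases both stereocentres of 20, so their configuration needs no control.

**20 to 8 and 17.** First O1–C2 is cut (retro-oxa-Michael) to hydroxychalcone 19. Then C8a–O1 and C4a–C4 are cut together, which turns ring A into aryne 18 (released from silyl triflate 8) and the rest into acid 17. These three cuts all lie in ring C and split the molecule into two halves of similar size. The acid supplies the nucleophilic oxygen and the electrophilic carbonyl carbon in the 1,2-relationship that an aryne accepts, and it already carries the C3 oxygen. The forward step must capture the aryne with the right orientation, transfer the acyl group to carbon and close ring C.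

**17 to 10 and 12.** The C=C bond of 17 (future C2–C3) is cut by a retro-aldol condensation: ester 16 comes from aldol 14 by dehydration, and 14 from enolate 13 of glycolate 10 and aldehyde 12. Compound 10 comes from 9 and compound 12 from 11, each by one acetal protection. The aldol route is chosen because both partners are one step from commercial materials.

**8 to 1.** The O–S bond of the triflate is cut to phenol 7 and the carbamate is put back to give 6. The C–Si bond is then cut: the silyl group is placed by directed ortho-lithiation (aryllithium 4) of carbamate 2, masked on nitrogen in the flask as 3 and silylated to 5. Both positions ortho to the oxygen of 1 are equivalent by symmetry, so the silyl group can only end up between the future triflate and a benzyloxy group, as the aryne requires.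

## Alternatives that were turned down

**Alternative 1:** Ring C is traced back to the five-membered ring of an aurone, (Z)-2-[4-(benzyloxy)-3-hydroxybenzylidene]-4,6-dihydroxybenzofuran-3(2H)-one A1 (Auwers flavonol synthesis).
- Key step: halogen is added across the exocyclic double bond and hot aqueous-alcoholic alkali opens the furanone at the halogenated ketal carbon. The phenoxide recloses on the benzylic carbon to give 4'-O-benzylquercetin A2.
- For: A1 should come from a single condensation, and the ring expansion lands directly on the flavonol oxidation level with the 3-hydroxyl in place. No dehydrogenation is needed, and the count to the core is the shortest of all four plans.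
- Against: A1 has two very electron-rich rings, so ring halogenation should compete with addition to the olefin. More seriously, A2 exposes hydroxyls on C3, C5, C7 and C3'. The 7-hydroxyl is the most acidic and accessible of them and would be sulfated with or before the two wanted positions. Protecting it selectively beside the 3- and 3'-hydroxyls has no clean solution and adds steps and separations.
- Comparison: on the ring-forming step Alternative 1 is at least as short and reaches the right oxidation state at once, which the chosen route does only after step 10. In return the chosen route gives a product, 20, in which each of the five oxygens already carries the group its fate requires.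

**Alternative 2:** Ring A is built by a Danheiser benzannulation of 3-(benzyloxy)cyclobut-2-en-1-one A3 with the siloxy diyne tert-butyl({1-[4-(benzyloxy)-3-(methoxymethoxy)phenyl]-5-[(triisopropylsilyl)oxy]penta-1,4-diyn-3-yl}oxy)dimethylsilane A4.
- Key step: heating opens A3 to a vinylketene, which adds to the siloxyalkyne. Four-electron opening, six-electron closure and tautomerisation then give phenol A5, 5-(benzyloxy)-2-{1-(tert-butyldimethylsilyloxy)-3-[4-(benzyloxy)-3-(methoxymethoxy)phenyl]prop-2-yn-1-yl}-3-(triisopropylsilyloxy)phenol.
- For: the regiochemistry is fixed by the pericyclic sequence and does not depend on a substituent-directed polar addition. The three oxygens of ring A each receive a different mask, and the conditions are neutral.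
- Against: the target needs no distinction between O5 and O7, and ring A with this pattern can be bought as 1. A4 combines a silyl ynol ether, a propargylic silyl ether and a second alkyne and would need a long synthesis of its own. After A5 there remain desilylation, oxidation to the ynone, a ring closure in which 5-exo attack competes with 6-endo, introduction of the missing C3 oxygen, and protecting-group changes. The stereocentre of A5 is destroyed on the way.
- Comparison: Alternative 2 is stronger on regiochemical certainty. It is much longer and lacks the C3 oxygen; the chosen route takes ring A from the shelf and spends its steps on ring C.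

**Alternative 3:** Only C8a–O1 is cut, and ring C is closed by intramolecular nucleophilic aromatic substitution in 1-[4-(benzyloxy)-3-(methoxymethoxy)phenyl]-2-(methoxymethoxy)-3-(2,4,6-trifluorophenyl)propane-1,3-dione A6.
- Key step: a carbonate base in a dipolar aprotic solvent forms the enolate of A6, whose oxygen displaces an ortho fluorine. The product is 2-[4-(benzyloxy)-3-(methoxymethoxy)phenyl]-5,7-difluoro-3-(methoxymethoxy)-4H-chromen-4-one A7.
- For: the closure is intramolecular, activated by the ortho carbonyl and free of any regiochemical question, since both ortho fluorines are equivalent. It gives the flavone level directly with both acetals on the right oxygens. It is probably the most dependable ring closure of the four.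
- Against: A7 carries fluorine where the target has oxygen at C5 and C7. Two further substitutions by a benzyl alcoholate are needed. The first alkoxy group deactivates the ring towards the second, C5 is hindered, and alkoxides can also add to C2 of a chromone and open the ring. A6 itself needs several steps from a polyfluoroaryl ketone.
- Comparison: Alternative 3 is stronger on predictability of the key step and needs no dehydrogenation. The chosen route has the C5 and C7 oxygens in place as benzyl ethers from the starting phenol, so after ring closure only functional-group steps of familiar kinds remain.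

Key step: step 9

## Route

Remark on the chemistry: the sulfate monoesters 23 and 24 are drawn and named as free acids, as in the target structure. At the bench they would be carried as pyridinium or sodium salts, and the acid form released only at the end by cation exchange in the cold, because aryl hydrogen sulfates hydrolyse under their own acidity.

Step 1
Reactants: 1 3,5-bis(benzyloxy)phenol
Product: 2 3,5-bis(benzyloxy)phenyl N-isopropylcarbamate
Conditions: i-PrNCO, Et3N (cat.), CH2Cl2, rt
Reagents that add atoms: isopropyl isocyanate, CC(C)N=C=O
Why: Base-catalysed addition of the phenol to the isocyanate (carbamoylation); the N–H carbamate is chosen because it directs lithiation strongly and can later be removed under mild E1cB conditions that a hindered aryl silane tolerates.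

Step 2
Reactants: 2 3,5-bis(benzyloxy)phenyl N-isopropylcarbamate
Product: 6 3,5-bis(benzyloxy)-2-(trimethylsilyl)phenyl N-isopropylcarbamate, via N-silyl carbamate 3 (not isolated), via aryllithium 4 (not isolated), via doubly silylated carbamate 5 (not isolated)
Conditions: TBSOTf, TMEDA, Et2O, 0 °C to rt; n-BuLi, TMEDA, −78 °C; TMSCl, −78 °C to rt; aq. NaHSO4
Reagents that add atoms: chlorotrimethylsilane, C[Si](C)(C)Cl; tert-butyldimethylsilyl trifluoromethanesulfonate, CC(C)(C)[Si](C)(C)OS(=O)(=O)C(F)(F)F (its silyl group stays only in 3, 4 and 5); n-butyllithium, [Li]CCCC (its lithium stays only in 4)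
Why: Directed ortho-metalation: the carbamate is silylated on nitrogen in the flask (3) so that n-BuLi deprotonates the ring and not N–H, and lithiation goes to the position between the carbamate oxygen and a benzyloxy group (4), where two directing groups cooperate and which is the same on either side by symmetry. Trapping with TMSCl gives 5 and the acidic work-up removes the labile N-silyl group; at −78 °C the chelation-assisted ring lithiation should outpace deprotonation of the benzylic CH2 groups.

Step 3
Reactants: 6 3,5-bis(benzyloxy)-2-(trimethylsilyl)phenyl N-isopropylcarbamate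
Product: 8 3,5-bis(benzyloxy)-2-(trimethylsilyl)phenyl trifluoromethanesulfonate, via silyl phenol 7 (not isolated)
Conditions: DBU, Et2NH, MeCN, 40 °C; then PhNTf2, rt
Reagents that add atoms: N-phenylbis(trifluoromethanesulfonimide), O=S(=O)(N(c1ccccc1)S(=O)(=O)C(F)(F)F)C(F)(F)F
Why: DBU deprotonates the carbamate N–H and the phenoxide of 7 is expelled (E1cB), the isocyanate fragment being scavenged by Et2NH as a urea; the phenoxide is triflated in the same flask. This is the usual end of the carbamate route to ortho-silylaryl triflates and avoids isolating the desilylation-prone phenol.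

Step 4
Reactants: 9 methyl glycolate
Product: 10 methyl (methoxymethoxy)acetate
Conditions: MOMCl, i-Pr2NEt, CH2Cl2, 0 °C to rt
Reagents that add atoms: chloromethyl methyl ether, COCCl
Why: O-Alkylation of the primary alcohol by the chloromethyl ether under amine base (acetal protection); the ester is untouched.

Step 5
Reactants: 11 4-(benzyloxy)-3-hydroxybenzaldehyde
Product: 12 4-(benzyloxy)-3-(methoxymethoxy)benzaldehyde
Conditions: MOMCl, i-Pr2NEt, CH2Cl2, 0 °C to rt
Reagents that add atoms: chloromethyl methyl ether, COCCl
Why: The same acetal protection on the phenol; the methoxymethyl group marks O3' for later sulfation and is orthogonal to the benzyl ether on O4'.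

Step 6
Reactants: 10 methyl (methoxymethoxy)acetate; 12 4-(benzyloxy)-3-(methoxymethoxy)benzaldehyde
Product: 14 methyl 3-[4-(benzyloxy)-3-(methoxymethoxy)phenyl]-3-hydroxy-2-(methoxymethoxy)propanoate, via lithium enolate 13 (not isolated)
Conditions: LiN(i-Pr)2 (LDA), THF, −78 °C; then 12; AcOH quench
Reagents that add atoms: lithium diisopropylamide, [Li]N(C(C)C)C(C)C (its lithium stays only in 13)
Why: Aldol addition of the lithium ester enolate 13 to the non-enolisable aldehyde at −78 °C; the two new stereocentres are not controlled (racemic syn/anti mixture) and need not be, since step 7 removes both.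

Step 7
Reactants: 14 methyl 3-[4-(benzyloxy)-3-(methoxymethoxy)phenyl]-3-hydroxy-2-(methoxymethoxy)propanoate
Product: 16 methyl (Z)-3-[4-(benzyloxy)-3-(methoxymethoxy)phenyl]-2-(methoxymethoxy)acrylate, via mesylate 15 (not isolated)
Conditions: MsCl, Et3N, CH2Cl2, 0 °C; then DBU, rt
Reagents that add atoms: methanesulfonyl chloride, CS(=O)(=O)Cl (its sulfonyl group stays only in 15)
Why: Mesylation of the benzylic alcohol and E1cB elimination by DBU through the ester enolate (dehydration of an aldol); both diastereomers of 14 converge on the more stable Z alkene with the aryl group trans to the ester. This geometry later places ring B trans to the ketone, as in an ordinary chalcone.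

Step 8
Reactants: 16 methyl (Z)-3-[4-(benzyloxy)-3-(methoxymethoxy)phenyl]-2-(methoxymethoxy)acrylate
Product: 17 (Z)-3-[4-(benzyloxy)-3-(methoxymethoxy)phenyl]-2-(methoxymethoxy)acrylic acid
Conditions: LiOH, THF/MeOH/H2O, rt; then 1 M HCl to pH 4, 0 °C
Reagents that add atoms: lithium hydroxide, [Li+].[OH-] (supplies the carboxyl oxygen that replaces OMe)
Why: Saponification of the methyl ester; the acetals and the benzyl ether are stable to hydroxide, and acidification only to pH 4 in the cold spares the enol acetal.

Step 9
Reactants: 8 3,5-bis(benzyloxy)-2-(trimethylsilyl)phenyl trifluoromethanesulfonate; 17 (Z)-3-[4-(benzyloxy)-3-(methoxymethoxy)phenyl]-2-(methoxymethoxy)acrylic acid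
Product: 20 rac-trans-5,7-bis(benzyloxy)-2-[4-(benzyloxy)-3-(methoxymethoxy)phenyl]-3-(methoxymethoxy)chroman-4-one, via aryne 18 (not isolated), via hydroxychalcone 19 (not isolated)
Conditions: CsF, THF, 125 °C (sealed tube)
Reagents that add atoms: none
Why: Fluoride removes the silyl group of 8 and triflate leaves, giving aryne 18, whose triple bond is polarised by the flanking benzyloxy group. The cesium carboxylate of 17 adds through oxygen to the distal aryne carbon (future C8a), because the charge then rests on the carbon next to the inductively withdrawing benzyloxy group (future C4a); the second benzyloxy group is too remote to overturn this. The aryl anion attacks the neighbouring ester carbonyl and the strained four-membered alkoxide opens to the ortho-acylphenoxide of 19, so that the aryne has in effect entered the carboxyl C–O bond; the high temperature favours this acyl shift over protonation to the plain aryl ester. The closest known reaction type is the fluoride-induced insertion of arynes into the C–O bond of carboxylic acids, which with α,β-unsaturated acids continues to chroman-4-ones. Ring C closes by 6-endo-trig oxa-Michael addition of the phenoxide to the β-carbon of the alkoxy enone, the 5-exo mode being attack at the α-carbon against the polarisation of the enone. C2 is set in this reversible addition and C3 on protonation of the enolate; both equilibrate (C2 by ring opening and reclosure, C3 by enolisation), so the trans isomer with both substituents equatorial should prevail, as a racemate. The diastereomer ratio is of no consequence, because step 10 removes both centres.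

Step 10
Reactants: 20 rac-trans-5,7-bis(benzyloxy)-2-[4-(benzyloxy)-3-(methoxymethoxy)phenyl]-3-(methoxymethoxy)chroman-4-one
Product: 21 5,7-bis(benzyloxy)-2-[4-(benzyloxy)-3-(methoxymethoxy)phenyl]-3-(methoxymethoxy)-4H-chromen-4-one
Conditions: DDQ, 1,4-dioxane, 100 °C
Reagents that add atoms: none
Why: Dehydrogenation of a flavanone to a flavone by DDQ: hydride is taken from C2, which is activated by O1 and by the para-benzyloxyphenyl ring in the same way as the CH2 of a p-alkoxybenzyl ether, and the C3 proton is then lost. Both stereocentres disappear; unsubstituted benzyl ethers and the acetals should not be oxidised under anhydrous conditions.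

Step 11
Reactants: 21 5,7-bis(benzyloxy)-2-[4-(benzyloxy)-3-(methoxymethoxy)phenyl]-3-(methoxymethoxy)-4H-chromen-4-one
Product: 22 5,7-bis(benzyloxy)-2-[4-(benzyloxy)-3-hydroxyphenyl]-3-hydroxy-4H-chromen-4-one
Conditions: HCl (aq.), MeOH/THF, 50 °C
Reagents that add atoms: none
Why: Acid-catalysed acetal exchange with methanol removes the enol acetal on O3 and the aryl acetal on O3'; aryl benzyl ethers and the chromone should survive dilute acid at this temperature. The product has free hydroxyls only where sulfate is wanted.

Step 12
Reactants: 22 5,7-bis(benzyloxy)-2-[4-(benzyloxy)-3-hydroxyphenyl]-3-hydroxy-4H-chromen-4-one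
Product: 23 5,7-bis(benzyloxy)-2-[4-(benzyloxy)-3-(sulfooxy)phenyl]-4-oxo-4H-chromen-3-yl hydrogen sulfate
Conditions: SO3·pyridine (excess), pyridine, 60 °C
Reagents that add atoms: sulfur trioxide–pyridine complex, [O-]S(=O)(=O)[n+]1ccccc1
Why: O-Sulfonation of the phenolic 3'-hydroxyl and the enolic 3-hydroxyl by the SO3–amine complex (sulfation of phenols). With only two hydroxyls free, the reaction is pushed to the bis-sulfate by excess reagent and warming, which the chelated 3-hydroxyl needs.

Step 13
Reactants: 23 5,7-bis(benzyloxy)-2-[4-(benzyloxy)-3-(sulfooxy)phenyl]-4-oxo-4H-chromen-3-yl hydrogen sulfate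
Product: 24 quercetin 3,3'-bis(hydrogen sulfate), 5,7-dihydroxy-2-[4-hydroxy-3-(sulfooxy)phenyl]-4-oxo-4H-chromen-3-yl hydrogen sulfate
Conditions: H2 (1 atm), Pd/C, MeOH/THF, rt
Reagents that add atoms: none
Why: Hydrogenolysis of the three aryl benzyl ethers over Pd/C; sulfate monoester salts are inert to hydrogen and the medium stays neutral, so no hydrolysis is expected. Hydrogen uptake is followed so that the reaction is stopped before C2=C3 of the chromone is reduced.

## Compound list

1 | 3,5-bis(benzyloxy)phenol | Oc1cc(OCc2ccccc2)cc(OCc2ccccc2)c1 | starting material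
2 | 3,5-bis(benzyloxy)phenyl N-isopropylcarbamate | CC(C)NC(=O)Oc1cc(OCc2ccccc2)cc(OCc2ccccc2)c1 | intermediate
3 | 3,5-bis(benzyloxy)phenyl N-(tert-butyldimethylsilyl)-N-isopropylcarbamate | CC(C)N(C(=O)Oc1cc(OCc2ccccc2)cc(OCc2ccccc2)c1)[Si](C)(C)C(C)(C)C | intermediate (not isolated)
4 | {2,4-bis(benzyloxy)-6-[(N-(tert-butyldimethylsilyl)-N-isopropylcarbamoyl)oxy]phenyl}lithium | [Li]c1c(OC(=O)N(C(C)C)[Si](C)(C)C(C)(C)C)cc(OCc2ccccc2)cc1OCc1ccccc1 | intermediate (not isolated)
5 | 3,5-bis(benzyloxy)-2-(trimethylsilyl)phenyl N-(tert-butyldimethylsilyl)-N-isopropylcarbamate | CC(C)N(C(=O)Oc1cc(OCc2ccccc2)cc(OCc2ccccc2)c1[Si](C)(C)C)[Si](C)(C)C(C)(C)C | intermediate (not isolated)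
6 | 3,5-bis(benzyloxy)-2-(trimethylsilyl)phenyl N-isopropylcarbamate | CC(C)NC(=O)Oc1cc(OCc2ccccc2)cc(OCc2ccccc2)c1[Si](C)(C)C | intermediate
7 | 3,5-bis(benzyloxy)-2-(trimethylsilyl)phenol | C[Si](C)(C)c1c(O)cc(OCc2ccccc2)cc1OCc1ccccc1 | intermediate (not isolated)
8 | 3,5-bis(benzyloxy)-2-(trimethylsilyl)phenyl trifluoromethanesulfonate | C[Si](C)(C)c1c(OS(=O)(=O)C(F)(F)F)cc(OCc2ccccc2)cc1OCc1ccccc1 | intermediate
9 | methyl glycolate | COC(=O)CO | starting material
10 | methyl (methoxymethoxy)acetate | COCOCC(=O)OC | intermediate
11 | 4-(benzyloxy)-3-hydroxybenzaldehyde | O=Cc1ccc(OCc2ccccc2)c(O)c1 | starting material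
12 | 4-(benzyloxy)-3-(methoxymethoxy)benzaldehyde | COCOc1cc(C=O)ccc1OCc1ccccc1 | intermediate
13 | lithium 1-methoxy-2-(methoxymethoxy)ethen-1-olate | [Li]OC(OC)=COCOC | intermediate (not isolated)
14 | methyl 3-[4-(benzyloxy)-3-(methoxymethoxy)phenyl]-3-hydroxy-2-(methoxymethoxy)propanoate (racemic syn/anti mixture) | COCOc1cc(C(O)C(OCOC)C(=O)OC)ccc1OCc1ccccc1 | intermediate
15 | methyl 3-[4-(benzyloxy)-3-(methoxymethoxy)phenyl]-2-(methoxymethoxy)-3-[(methylsulfonyl)oxy]propanoate (racemic syn/anti mixture) | COCOc1cc(C(OS(C)(=O)=O)C(OCOC)C(=O)OC)ccc1OCc1ccccc1 | intermediate (not isolated)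
16 | methyl (Z)-3-[4-(benzyloxy)-3-(methoxymethoxy)phenyl]-2-(methoxymethoxy)acrylate | COC(=O)/C(OCOC)=C/c1ccc(OCc2ccccc2)c(OCOC)c1 | intermediate
17 | (Z)-3-[4-(benzyloxy)-3-(methoxymethoxy)phenyl]-2-(methoxymethoxy)acrylic acid | OC(=O)/C(OCOC)=C/c1ccc(OCc2ccccc2)c(OCOC)c1 | intermediate
18 | 3,5-bis(benzyloxy)benzyne (1,2-didehydro-3,5-bis(benzyloxy)benzene) | C1#CC(OCc2ccccc2)=CC(OCc2ccccc2)=C1 | intermediate (not isolated)
19 | (Z)-1-[2,4-bis(benzyloxy)-6-hydroxyphenyl]-3-[4-(benzyloxy)-3-(methoxymethoxy)phenyl]-2-(methoxymethoxy)prop-2-en-1-one (present as its cesium phenoxide) | COCOc1cc(/C=C(\OCOC)C(=O)c2c(O)cc(OCc3ccccc3)cc2OCc2ccccc2)ccc1OCc1ccccc1 | intermediate (not isolated)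
20 | rac-trans-5,7-bis(benzyloxy)-2-[4-(benzyloxy)-3-(methoxymethoxy)phenyl]-3-(methoxymethoxy)chroman-4-one ((2R,3R) enantiomer drawn) | COCOc1cc(ccc1OCc1ccccc1)[C@@H]1[C@H](C(=O)c2c(OCc3ccccc3)cc(OCc3ccccc3)cc2O1)OCOC | intermediate
21 | 5,7-bis(benzyloxy)-2-[4-(benzyloxy)-3-(methoxymethoxy)phenyl]-3-(methoxymethoxy)-4H-chromen-4-one | COCOc1cc(ccc1OCc1ccccc1)-c1oc2cc(OCc3ccccc3)cc(OCc3ccccc3)c2c(=O)c1OCOC | intermediate
22 | 5,7-bis(benzyloxy)-2-[4-(benzyloxy)-3-hydroxyphenyl]-3-hydroxy-4H-chromen-4-one | Oc1cc(ccc1OCc1ccccc1)-c1oc2cc(OCc3ccccc3)cc(OCc3ccccc3)c2c(=O)c1O | intermediate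
23 | 5,7-bis(benzyloxy)-2-[4-(benzyloxy)-3-(sulfooxy)phenyl]-4-oxo-4H-chromen-3-yl hydrogen sulfate | O=S(=O)(O)Oc1cc(ccc1OCc1ccccc1)-c1oc2cc(OCc3ccccc3)cc(OCc3ccccc3)c2c(=O)c1OS(=O)(=O)O | intermediate
24 | quercetin 3,3'-bis(hydrogen sulfate) | O=c1c(OS(=O)(=O)O)c(-c2ccc(O)c(OS(=O)(=O)O)c2)oc2cc(O)cc(O)c12 | target

## Step count and risks

Total step count: 13.
Longest linear sequence: 9 steps (steps 5, 6, 7, 8, 9, 10, 11, 12, 13 from aldehyde 11; the branch from 9 through step 4 is equally long, and the ring A branch from 1 counts 8).

**Step 9 (key step).** Several processes can divert the cascade.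
- The aryl anion formed after carboxylate addition may be protonated by unreacted acid before it reaches the carbonyl, so that only O-arylation without acyl transfer results.
- The aryl anion may add to the β-carbon of the cinnamoyl unit instead of the carbonyl carbon.
- Orientation of the aryne capture may leak, because the remote benzyloxy group exerts a small opposing inductive pull.
- The phenoxide or the enolate of the product may be arylated by further aryne.
- The acetals may be lost at 125 °C in the presence of bifluoride.

Fallback by acylation of an aryllithium instead of aryne capture, setting out from 17 and from 2 and coming back at 20. Acid 17 would be coupled with N,O-dimethylhydroxylamine (carbodiimide, CH2Cl2) to the amide (Z)-3-[4-(benzyloxy)-3-(methoxymethoxy)phenyl]-N-methoxy-2-(methoxymethoxy)-N-methylacrylamide F1. Carbamate 2 would be taken to aryllithium 4 exactly as in step 2 and quenched with F1 at −78 °C. The acidic work-up removes the N-silyl group and releases the ketone 3,5-bis(benzyloxy)-2-{(Z)-3-[4-(benzyloxy)-3-(methoxymethoxy)phenyl]-2-(methoxymethoxy)acryloyl}phenyl N-isopropylcarbamate F2. DBU and Et2NH in MeCN, as in step 3, would then strip the carbamate, and the phenoxide of 19 set free closes to 20 in the same flask.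

**Step 2.** Deprotonation of a benzylic CH2 of the benzyl ethers, followed by anionic rearrangement, or lithiation between the two benzyloxy groups, may compete with the wanted ring lithiation and lower the regiochemical purity of the silane.

Fallback by halogen–metal exchange, setting out from 1 and coming back at 8. Ortho-bromination (NBS, cat. i-Pr2NH, CH2Cl2; both ortho positions are the same) would give 3,5-bis(benzyloxy)-2-bromophenol F3. Silylation on oxygen with hexamethyldisilazane would give [3,5-bis(benzyloxy)-2-bromophenoxy]trimethylsilane F4. With n-BuLi at −78 °C, bromine–lithium exchange, which is much faster than benzylic deprotonation, is followed by a 1,3-shift of silicon from oxygen to carbon (retro-Brook rearrangement) to the lithium salt of 7. Tf2O then gives 8.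

**Step 10.** Hydride abstraction may be slow for a flavanone that lacks a free 5-hydroxyl and carries an alkoxy group on C3, and prolonged heating with the quinone may start oxidative cleavage of benzyl ethers. Partial loss of the acetals would not matter, since step 11 removes them.

Fallback by changing the order of deprotection and oxidation, setting out from 20 and coming back at 22. Acid under the conditions of step 11 would give the dihydroflavonol trans-5,7-bis(benzyloxy)-2-[4-(benzyloxy)-3-hydroxyphenyl]-3-hydroxychroman-4-one F5. Iodine with KOAc in warm acetic acid, the long-established dehydrogenation of 3-hydroxyflavanones to flavonols, would then give 22.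

**Step 12.** Sulfation may stop at the monosulfate, because the 3-hydroxyl is hydrogen-bonded to the C4 carbonyl and crowded by ring B, and the very polar bis-sulfate salt is hard to purify from partly sulfated material.

Fallback through protected sulfate diesters, setting out from 22 and coming back at 24 without passing 23. 2,2,2-Trichloroethyl chlorosulfate with Et3N and DMAP in THF would give the neutral, chromatographable 5,7-bis(benzyloxy)-2-{4-(benzyloxy)-3-[(2,2,2-trichloroethoxy)sulfonyloxy]phenyl}-4-oxo-4H-chromen-3-yl 2,2,2-trichloroethyl sulfate F6. Pd/C with HCO2NH4 in methanol would then remove both trichloroethyl groups by reductive fragmentation and the three benzyl groups by transfer hydrogenolysis, giving 24 as its ammonium salt.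

## Further compounds

F1 | step 9 | (Z)-3-[4-(benzyloxy)-3-(methoxymethoxy)phenyl]-N-methoxy-2-(methoxymethoxy)-N-methylacrylamide | CON(C)C(=O)/C(OCOC)=C/c1ccc(OCc2ccccc2)c(OCOC)c1
F2 | step 9 | 3,5-bis(benzyloxy)-2-{(Z)-3-[4-(benzyloxy)-3-(methoxymethoxy)phenyl]-2-(methoxymethoxy)acryloyl}phenyl N-isopropylcarbamate | CC(C)NC(=O)Oc1cc(OCc2ccccc2)cc(OCc2ccccc2)c1C(=O)/C(OCOC)=C/c1ccc(OCc2ccccc2)c(OCOC)c1
F3 | step 2 | 3,5-bis(benzyloxy)-2-bromophenol | Oc1cc(OCc2ccccc2)cc(OCc2ccccc2)c1Br
F4 | step 2 | [3,5-bis(benzyloxy)-2-bromophenoxy]trimethylsilane | C[Si](C)(C)Oc1cc(OCc2ccccc2)cc(OCc2ccccc2)c1Br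
F5 | step 10 | rac-trans-5,7-bis(benzyloxy)-2-[4-(benzyloxy)-3-hydroxyphenyl]-3-hydroxychroman-4-one ((2R,3R) enantiomer drawn) | Oc1cc(ccc1OCc1ccccc1)[C@@H]1[C@H](C(=O)c2c(OCc3ccccc3)cc(OCc3ccccc3)cc2O1)O
F6 | step 12 | 5,7-bis(benzyloxy)-2-{4-(benzyloxy)-3-[(2,2,2-trichloroethoxy)sulfonyloxy]phenyl}-4-oxo-4H-chromen-3-yl 2,2,2-trichloroethyl sulfate | O=S(=O)(OCC(Cl)(Cl)Cl)Oc1cc(ccc1OCc1ccccc1)-c1oc2cc(OCc3ccccc3)cc(OCc3ccccc3)c2c(=O)c1OS(=O)(=O)OCC(Cl)(Cl)Cl
A1 | alternative 1 | (Z)-2-[4-(benzyloxy)-3-hydroxybenzylidene]-4,6-dihydroxybenzofuran-3(2H)-one | O=C1/C(=C/c2ccc(OCc3ccccc3)c(O)c2)Oc2cc(O)cc(O)c21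
A2 | alternative 1 | 4'-O-benzylquercetin, 2-[4-(benzyloxy)-3-hydroxyphenyl]-3,5,7-trihydroxy-4H-chromen-4-one | O=c1c(O)c(-c2ccc(OCc3ccccc3)c(O)c2)oc2cc(O)cc(O)c12
A3 | alternative 2 | 3-(benzyloxy)cyclobut-2-en-1-one | O=C1CC(OCc2ccccc2)=C1
A4 | alternative 2 | tert-butyl({1-[4-(benzyloxy)-3-(methoxymethoxy)phenyl]-5-[(triisopropylsilyl)oxy]penta-1,4-diyn-3-yl}oxy)dimethylsilane (racemic) | CC(C)[Si](OC#CC(O[Si](C)(C)C(C)(C)C)C#Cc1ccc(OCc2ccccc2)c(OCOC)c1)(C(C)C)C(C)C
A5 | alternative 2 | 5-(benzyloxy)-2-{1-(tert-butyldimethylsilyloxy)-3-[4-(benzyloxy)-3-(methoxymethoxy)phenyl]prop-2-yn-1-yl}-3-(triisopropylsilyloxy)phenol (racemic, one enantiomer drawn) | Oc1cc(OCc2ccccc2)cc(O[Si](C(C)C)(C(C)C)C(C)C)c1[C@@H](O[Si](C)(C)C(C)(C)C)C#Cc1ccc(OCc2ccccc2)c(OCOC)c1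
A6 | alternative 3 | 1-[4-(benzyloxy)-3-(methoxymethoxy)phenyl]-2-(methoxymethoxy)-3-(2,4,6-trifluorophenyl)propane-1,3-dione (racemic) | COCOc1cc(ccc1OCc1ccccc1)C(=O)C(OCOC)C(=O)c1c(F)cc(F)cc1F
A7 | alternative 3 | 2-[4-(benzyloxy)-3-(methoxymethoxy)phenyl]-5,7-difluoro-3-(methoxymethoxy)-4H-chromen-4-one | O=c1c(OCOC)c(-c2ccc(OCc3ccccc3)c(OCOC)c2)oc2cc(F)cc(F)c12
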